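The numbers are those of an exercise; the run is a simulation.

The forward rate of the first step on the electrophile starts 1.4 times that of the quenching step, so two consumers act from the first minute.

electrophile 20 mM; nucleophile 2.00 equiv; free base 0.500 equiv; protic impurity 6.00 mM; time 20 min

    electrophile + nucleophile ⇌ acid set free + target (K1 = 0.23, k1 = 2.32 M⁻¹ min⁻¹)
    nucleophile + acid set free ⇌ protonated nucleophile, settled at all times (K2 = 12300 M⁻¹)
    acid set free + free base ⇌ salt of the base, settled at all times (K3 = 67800 M⁻¹)
    electrophile + target → side product (k4 = 8.02 M⁻¹ min⁻¹)
    electrophile + protic impurity → quenched substrate (k5 = 10.7 M⁻¹ min⁻¹)

- a species is counted by the electrophile in it: one side product counts as two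
- run time (flask): 20 min

- part of the electrophile that has reacted at 20 min
- share of the unused nucleophile that is free and not bound as protonated nucleophile, at 20 min

Every step that uses electrophile is first order in it. With partners held at their charge, the pseudo-first-order constant is 0.157 min⁻¹, and 95.7% reacts by 20 min. The objection is that partners run down and target becomes a third consumer.

The way back through the first step can be dropped. The binding terms of nucleophile and free base are 490 and 680, so hardly any of the acid stays free.

Nucleophile is taken at its charge less 0.5 of the electrophile charge: N̄ = 30.0 mM, a judgement. Target is made and lost in proportion to electrophile, which cancels, so target climbs towards a ceiling of 8.68 mM. Its half-life by the side step, 4.3 min, is shorter than the run. Target and impurity are each taken at 0.5 of ceiling and charge.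

Replacing each curve by its mean gives 0.136 min⁻¹: this is the mean pull λ, the time-mean first-order constant of electrophile loss. So 93.5% reacts.

Impurity's 0.5 is the next doubt, and it stays open: λ needs a time mean, and that mean is not computed here. The impurity term is 0.0321 min⁻¹ of the 0.136 min⁻¹, and it remains a judgement. The free share is not reckoned here.

The forecast gives 92% and 84.3%, slightly below this reckoning on conversion, holding that “acid set free is shared between the base and the nucleophile”.

The flask gives 92.9% reacted, with 84.0% of the unused nucleophile free, and both forecast values hold. The flask keeps 7.1% of its electrophile, which reads as a mean pull of 0.132 min⁻¹ against the reckoned 0.136 min⁻¹. The neighbour flask, charged with 1.20 equiv of nucleophile, takes N̄ = 14.0 mM. Its target ceiling falls with N̄, so its mean pull is 0.0808 min⁻¹, and 80.1% should react. That neighbour flask gives 82.4%.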